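Over 6.0 h this flask sends its starting material through the open intermediate, and the question is how much of that reaches the target.

starting material 1.0 M; gas 150 mM (held); capture agent 0.300 M; time 6.0 h

    starting material + reagent → open intermediate (k1 = 17 M⁻¹ h⁻¹)
    open intermediate → target (k2 = 0.78 h⁻¹)
    gas ⇌ reagent, rate k3*(csat - [reagent]) (k3 = 31 h⁻¹, csat = 150 mM)
    open intermediate + capture agent → trapped intermediate (k4 = 0.82 M⁻¹ h⁻¹)

- at the start none of reagent is dissolved
- run time (flask): 6.0 h

* the target standing at 6.0 h, as a percentage of the starting material charged
* concentration of reagent in solution at 6.0 h, in percent of saturation

At the charge, the open intermediate has a half-life of 2.8 h by capture and 0.89 h by the step to target, so capture takes 24.0 % of it. On 1.0 M of starting material that makes 0.240 M trapped, or 80.0 % of the capture agent, but at the 0.0602 M of capture agent then left the same sum gives capture a share of 5.96 %. These two numbers do not go together.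

I divide the capture rate by the target rate, so that time and c(open intermediate) drop out. What remains is c(capture agent) times the selectivity factor, the capture constant over the target constant, 1.05 M⁻¹, and so c(capture agent) = 0.300 M · exp(−1.05 · c(target)).

Into a solution kept empty the gas can deliver up to 2790 % of the charge by 6.0 h, more than the charge, so I let the starting material finish. With the open intermediate also finished, c(target) is 1.0 M minus the capture agent consumed. Iterating from 1.0 M gives 0.805 M, 0.829 M, 0.826 M and 0.826 M, which is 82.6 %. The half-life of 0.89 h by the step to target alone is shorter than 6.0 h, so I expect the flask to stand slightly below that.

The forecast gives 81.9 %, within 80.5 % to 82.6 %, and 100 % of saturation: “With nothing left to consume it, reagent returns to saturation”.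

The simulation gives 81.9 % target and >99.9 % of saturation, with 0.787 % of the charge still open intermediate. At that target the rule leaves 42.3 % of the capture agent's charge, and the flask holds 42.3 %. In the neighbouring flask, charged with 2.5 M of starting material, the same iteration gives 2.22 M, then 2.23 M, which is 89.2 % of its charge. At 6.00 h that neighbouring flask holds 1.39 % of its charge as open intermediate and 87.8 % as target.

(All constants belong to no real substance.)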